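In the early seconds substrate and activator combine to the activated form, which either closes to ring or is caught by a second substrate as open dimer, while ring itself passes on to over-reaction product.

common to all: substrate 0.0010 M; activator 0.900 equiv; time 12 s
- dusk: temperature 25 °C
- spring: temperature 55 °C
- midnight: temperature 115 °C
- noon: temperature 85 °C

    ring → over-reaction product (k1 = 6.82 × 10⁻⁵ s⁻¹, Ea1 = 100 kJ mol⁻¹)
    substrate + activated form → open dimer (k2 = 3780 L mol⁻¹ s⁻¹, Ea2 = 31.0 kJ mol⁻¹)
    activated form → ring (k3 = 2.77 s⁻¹, Ea3 = 69.0 kJ mol⁻¹)
    substrate + activator → activated form (k4 = 93.4 L mol⁻¹ s⁻¹, Ea4 = 48.0 kJ mol⁻¹)
    (constants at 25 °C)

- in percentages every species weighs as the substrate in it: one open dimer counts as two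
- constants are those at 25 °C; use the activation energies for any other temperature

* the flask that comes out highest in amount of ring, in percent of the substrate charged, or "all alike" when all lie within 1.5 percentage points (dusk / spring / midnight / noon / all alike)
* ring at the end, in percent of the substrate charged, dusk
* ring at the end, in percent of the substrate charged, spring
* ring at the end, in percent of the substrate charged, midnight
* ring at the end, in percent of the substrate charged, noon

Activator is charged in the smaller amount, 0.900 equiv, and its balance is the place to begin. In fractions of the substrate charged, every activator used stands in one of four places:

activator used = ring + over-reaction product + activated form + half the open dimer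

Ring at the end can therefore be reckoned as a product of three factors:

ring ≈ activator used × closing share × keep

The activator used comes from treating substrate and activator as falling together, so that the reciprocal of the amount grows steadily with time. The closing share is the ring-closure rate over the sum of the ring-closure and capture rates, taken at the full charge of substrate.

The third factor carries the argument. At noon the ring-loss constant has grown to 0.0587 s⁻¹, so the keep, the fraction of ring formed at the start that still stands at the end, is exp(−ring-loss constant × time) = 0.494. The reckoning for each flask then runs:

dusk: 0.452 × 0.423 × 0.999 = 0.191

spring: 0.770 × 0.748 × 0.968 = 0.558

noon: 0.866 × 0.905 × 0.494 = 0.388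

At midnight the keep is 7.92 × 10⁻⁵, so this reckoning puts spring highest.

Turned round, noon passes spring once its keep reaches 0.711, which is more than the 0.494 reckoned. The product of ring-loss constant and time at noon must then be 0.341 instead of 0.705.

The forecast names spring, with 22.8% at dusk, 63.4% at spring, 45% at noon and 0.02% at midnight, on the ground that “Heating favours ring closure over dimerisation”. Its spring and noon figures stand above the reckoning here, though the winner is the same.

The simulation gives spring highest: 63.5% against 44.6% at noon, 22.9% at dusk and 0.0180% at midnight. Noon held 60.3% ring at 6.00 s and over-reaction product 39.5% at 12.0 s. Ring over ring plus over-reaction product at the end of noon is 0.530, beside the keep of 0.494. For a flask kept at 90 °C the keep reckons to 0.327, and that flask ends with ring over ring plus over-reaction product at 0.360.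

The constants are invented; no experiment stands behind them.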